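Ring A, the benzoic acid ring (position 1 CO2H, 2 OH, 3 H, 4 OH, 5 the ether oxygen, 6 pentyl), is a folded tetraketide: its ether-bearing carbon 5 is C6 of a 3,5,7-trioxododecanoate chain, an sp3 carbon between two ketones. The ring B aryloxy group is therefore attached there by carbene O–H insertion, not by coupling two hindered arenes. One base-mediated aldol condensation (chain C2 onto the C7 ketone, then loss of water) joins ring A carbons 1 and 6 and closes ring A as the fully substituted resorcylate. Its precursor is the allyl triketo ester bearing the complete ring B, released from a dioxinone by ketene trapping; mild deallylation then frees the acid.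

Key step: step 10

Remark: the target has no stereocentre; the stereocentres of the transient aldol adduct 18 are left undefined because all of them become aromatic carbons.

Step 1
Reactants: 1 3,5-dimethoxybenzonitrile; 2 n-butylmagnesium chloride
Product: 4 1-(3,5-dimethoxyphenyl)pentan-1-one, via chloromagnesium ketimide 3 (not isolated)
Conditions: n-BuMgCl (1.3 equiv), CuBr (2 mol %), THF, reflux; then 2 M aq. HCl, rt
Reagents that add atoms: water, O
Why: Grignard addition to the aryl nitrile stops at the N-magnesio ketimine 3, which is inert to a second addition and is hydrolysed to the ketone by aqueous acid, the standard nitrile-to-ketone synthesis.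

Step 2
Reactants: 4 1-(3,5-dimethoxyphenyl)pentan-1-one
Product: 5 1-(2-bromo-3,5-dimethoxyphenyl)pentan-1-one
Conditions: NBS (1.05 equiv), MeCN, 0 °C to rt
Reagents that add atoms: N-bromosuccinimide, O=C1CCC(=O)N1Br
Why: Electrophilic aromatic bromination with NBS should go to C2, which is para to one methoxy group and ortho to the other, not to the crowded C4 between the two methoxy groups, and the ring is far more reactive than the ketone α-position under acid-free conditions.

Step 3
Reactants: 5 1-(2-bromo-3,5-dimethoxyphenyl)pentan-1-one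
Product: 6 methyl 2,4-dimethoxy-6-pentanoylbenzoate
Conditions: Pd(OAc)2 (5 mol %), Xantphos (10 mol %), CO (5 bar), Et3N (2 equiv), MeOH–toluene 1:1, 90 °C
Reagents that add atoms: carbon monoxide, [C-]#[O+]; methanol, CO
Why: Palladium-catalysed alkoxycarbonylation (Heck carbonylation) of the aryl bromide by oxidative addition, CO insertion and methanolysis of the acylpalladium should give the methyl ester, the wide-bite-angle ligand and CO pressure being chosen for the doubly ortho-substituted bromide while methanol intercepts the acyl complex before the ketone enol can.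

Step 4
Reactants: 6 methyl 2,4-dimethoxy-6-pentanoylbenzoate
Product: 7 methyl 2-hydroxy-4-methoxy-6-pentanoylbenzoate
Conditions: BCl3 (1.5 equiv), CH2Cl2, −78 to 0 °C; then H2O
Reagents that add atoms: none
Why: Chelation-controlled Lewis-acid ether cleavage, in which BCl3 bridges the ester carbonyl and the adjacent C2 methoxy oxygen in a six-membered chelate and chloride removes only that methyl group, whereas the C4 methoxy has no neighbouring carbonyl and the ketone has no ortho ether.

Step 5
Reactants: 8 2,2,6-trimethyl-4H-1,3-dioxin-4-one; 9 acetyl chloride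
Product: 10 2,2-dimethyl-6-(2-oxopropyl)-4H-1,3-dioxin-4-one
Conditions: 8 (2.0 equiv), LiN(SiMe3)2 (2.0 equiv), THF, −78 °C; then 9 (1.0 equiv), −78 °C; 1 M HCl
Reagents that add atoms: none
Why: Vinylogous Claisen C-acylation, in which the lithium dienolate of 8 reacts at its γ-carbon with the acid chloride and the second equivalent of dienolate absorbs the more acidic keto-dioxinone product so that it is not acylated twice.

Step 6
Reactants: 10 2,2-dimethyl-6-(2-oxopropyl)-4H-1,3-dioxin-4-one; 11 hexanoyl chloride
Product: 12 6-(2,4-dioxononyl)-2,2-dimethyl-4H-1,3-dioxin-4-one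
Conditions: 10 (2.0 equiv), LiN(i-Pr)2 (4.1 equiv), THF, −78 °C; then 11 (1.0 equiv), −78 to −40 °C; 1 M HCl
Reagents that add atoms: none
Why: Dianion Claisen acylation, in which double deprotonation of 10 gives a dianion whose terminal, last-formed carbanion is the most nucleophilic site and is acylated by hexanoyl chloride, the excess dianion covering the acidity of the resulting 1,3-diketone.

Step 7
Reactants: 12 6-(2,4-dioxononyl)-2,2-dimethyl-4H-1,3-dioxin-4-one
Product: 13 6-(3-diazo-2,4-dioxononyl)-2,2-dimethyl-4H-1,3-dioxin-4-one
Conditions: 4-acetamidobenzenesulfonyl azide (1.05 equiv), Et3N (1.1 equiv), MeCN, 0 °C, 1 h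
Reagents that add atoms: 4-acetamidobenzenesulfonyl azide, CC(=O)Nc1ccc(cc1)S(=O)(=O)N=[N+]=[N-]
Why: Regitz diazo transfer to the most acidic methylene, the one between the two ketones (C6 of the future chain), whose triethylammonium enolate should add to the sulfonyl azide at 0 °C faster than the amine can trigger aldol closure of the dioxinone, and once C6 carries the diazo group that closure can no longer aromatise.

Step 8
Reactants: 13 6-(3-diazo-2,4-dioxononyl)-2,2-dimethyl-4H-1,3-dioxin-4-one; 7 methyl 2-hydroxy-4-methoxy-6-pentanoylbenzoate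
Product: 14 methyl 2-{[1-(2,2-dimethyl-4-oxo-4H-1,3-dioxin-6-yl)-2,4-dioxononan-3-yl]oxy}-4-methoxy-6-pentanoylbenzoate
Conditions: Rh2(OAc)4 (2 mol %), toluene, 70 °C, 13 (1.3 equiv) added slowly to 7; short silica plug
Reagents that add atoms: none
Why: Rh2(OAc)4-catalysed carbene O–H insertion of a 2-diazo-1,3-dicarbonyl compound into a phenol (rhodium carbenoid, then oxonium ylide and proton shift) should form the hindered C6–O aryl ether under neutral conditions, so that neither the base-sensitive diketo-dioxinone nor the ring B ketone and ester meet a base, while slow addition keeps the carbenoid concentration low against dimerisation and C–H insertion into the pentyl chain.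

Step 9
Reactants: 14 methyl 2-{[1-(2,2-dimethyl-4-oxo-4H-1,3-dioxin-6-yl)-2,4-dioxononan-3-yl]oxy}-4-methoxy-6-pentanoylbenzoate; 15 allyl alcohol
Product: 17 allyl 6-[5-methoxy-2-(methoxycarbonyl)-3-pentanoylphenoxy]-3,5,7-trioxododecanoate, via acylketene 16 (not isolated)
Conditions: allyl alcohol (5 equiv), toluene, 105 °C, 1.5 h; concentrate, use crude
Reagents that add atoms: none
Why: Thermal retro-hetero-Diels–Alder cleavage of the dioxinone expels acetone and gives acylketene 16, which the excess allyl alcohol should capture as the β-keto allyl ester faster than the enolised diketone can lactonise onto it.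

Step 10
Reactants: 17 allyl 6-[5-methoxy-2-(methoxycarbonyl)-3-pentanoylphenoxy]-3,5,7-trioxododecanoate
Product: 19 allyl 2,4-dihydroxy-5-[5-methoxy-2-(methoxycarbonyl)-3-pentanoylphenoxy]-6-pentylbenzoate, via cyclic aldol adduct 18 (not isolated)
Conditions: Cs2CO3 (2 equiv), THF–i-PrOH 4:1, 0 °C to rt; then 1 M HCl
Reagents that add atoms: none
Why: Cs2CO3 deprotonates the chain reversibly, the C2 enolate (between ester C1 and ketone C3) adds to the C7 ketone to give the cyclic aldol 18, and E1cB loss of water followed by enolisation of C3 and C5 gives the benzene ring, the acid finish completing the dehydration. The closest known reaction is the base-mediated aldol aromatisation of 3,5,7-triketo esters to 6-alkyl-2,4-dihydroxybenzoates, applied here to a chain that carries an aryloxy group on C6. Ring A closes in a 6-(enolendo)-exo-trig mode and the new bond joins ring A carbons 1 and 6 (chain C2–C7). No stereocentre has to be controlled, since C2, C6 and C7 of 18 all end as aromatic carbons. The chemoselectivity needed (C2 onto C7 in preference to C8 onto C3, to attack of the C6 carbanion on the ring B ester, and to lactonisation to a pyranone) rests on C2 being far more acidic than C8, on the C6 carbanion being a stabilised tertiary centre facing a 2,6-disubstituted benzoate whose adduct cannot aromatise and reverts, and on the C2–C7 adduct alone draining irreversibly to an arene. The aryloxy group sits α and not β to the ketones, so E1cB cannot expel it, and the weak base in a medium free of methoxide limits retro-Claisen cleavage and leaves the ring B ketone alone.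

Step 11
Reactants: 19 allyl 2,4-dihydroxy-5-[5-methoxy-2-(methoxycarbonyl)-3-pentanoylphenoxy]-6-pentylbenzoate
Product: 20 2,4-dihydroxy-5-[5-methoxy-2-(methoxycarbonyl)-3-pentanoylphenoxy]-6-pentylbenzoic acid
Conditions: Pd(PPh3)4 (5 mol %), morpholine (5 equiv), THF, rt; cold dilute HCl work-up
Reagents that add atoms: none
Why: Tsuji–Trost deallylation, in which zerovalent palladium ionises the allyl ester to a π-allyl complex that morpholine intercepts, should free the acid at room temperature without touching the hindered methyl ester, the ketone or the decarboxylation-prone salicylic acid.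

Compound list
1 | 3,5-dimethoxybenzonitrile | COc1cc(OC)cc(C#N)c1 | starting material
2 | n-butylmagnesium chloride | CCCC[Mg]Cl | starting material
3 | N-(chloromagnesio)-1-(3,5-dimethoxyphenyl)pentan-1-imine | CCCCC(=N[Mg]Cl)c1cc(OC)cc(OC)c1 | intermediate
4 | 1-(3,5-dimethoxyphenyl)pentan-1-one | CCCCC(=O)c1cc(OC)cc(OC)c1 | intermediate
5 | 1-(2-bromo-3,5-dimethoxyphenyl)pentan-1-one | CCCCC(=O)c1cc(OC)cc(OC)c1Br | intermediate
6 | methyl 2,4-dimethoxy-6-pentanoylbenzoate | CCCCC(=O)c1cc(OC)cc(OC)c1C(=O)OC | intermediate
7 | methyl 2-hydroxy-4-methoxy-6-pentanoylbenzoate | CCCCC(=O)c1cc(OC)cc(O)c1C(=O)OC | intermediate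
8 | 2,2,6-trimethyl-4H-1,3-dioxin-4-one | CC1=CC(=O)OC(C)(C)O1 | starting material
9 | acetyl chloride | CC(Cl)=O | starting material
10 | 2,2-dimethyl-6-(2-oxopropyl)-4H-1,3-dioxin-4-one | CC(=O)CC1=CC(=O)OC(C)(C)O1 | intermediate
11 | hexanoyl chloride | CCCCCC(=O)Cl | starting material
12 | 6-(2,4-dioxononyl)-2,2-dimethyl-4H-1,3-dioxin-4-one | CCCCCC(=O)CC(=O)CC1=CC(=O)OC(C)(C)O1 | intermediate
13 | 6-(3-diazo-2,4-dioxononyl)-2,2-dimethyl-4H-1,3-dioxin-4-one | CCCCCC(=O)C(=[N+]=[N-])C(=O)CC1=CC(=O)OC(C)(C)O1 | intermediate
14 | methyl 2-{[1-(2,2-dimethyl-4-oxo-4H-1,3-dioxin-6-yl)-2,4-dioxononan-3-yl]oxy}-4-methoxy-6-pentanoylbenzoate | CCCCCC(=O)C(Oc1cc(OC)cc(C(=O)CCCC)c1C(=O)OC)C(=O)CC2=CC(=O)OC(C)(C)O2 | intermediate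
15 | allyl alcohol | C=CCO | starting material
16 | methyl 4-methoxy-2-[(1,3,5,7-tetraoxododec-1-en-6-yl)oxy]-6-pentanoylbenzoate (the acylketene, chain O=C=CH–CO–CH2–CO–CH(OAr)–CO–pentyl) | CCCCCC(=O)C(Oc1cc(OC)cc(C(=O)CCCC)c1C(=O)OC)C(=O)CC(=O)C=C=O | intermediate
17 | allyl 6-[5-methoxy-2-(methoxycarbonyl)-3-pentanoylphenoxy]-3,5,7-trioxododecanoate | C=CCOC(=O)CC(=O)CC(=O)C(Oc1cc(OC)cc(C(=O)CCCC)c1C(=O)OC)C(=O)CCCCC | intermediate
18 | allyl 2-hydroxy-3-[5-methoxy-2-(methoxycarbonyl)-3-pentanoylphenoxy]-4,6-dioxo-2-pentylcyclohexane-1-carboxylate (diastereomer mixture, configuration undefined) | CCCCCC1(O)C(C(=O)OCC=C)C(=O)CC(=O)C1Oc2cc(OC)cc(C(=O)CCCC)c2C(=O)OC | intermediate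
19 | allyl 2,4-dihydroxy-5-[5-methoxy-2-(methoxycarbonyl)-3-pentanoylphenoxy]-6-pentylbenzoate | CCCCCc1c(Oc2cc(OC)cc(C(=O)CCCC)c2C(=O)OC)c(O)cc(O)c1C(=O)OCC=C | intermediate
20 | 2,4-dihydroxy-5-[5-methoxy-2-(methoxycarbonyl)-3-pentanoylphenoxy]-6-pentylbenzoic acid | CCCCCc1c(Oc2cc(OC)cc(C(=O)CCCC)c2C(=O)OC)c(O)cc(O)c1C(=O)O | target

Total step count: 11. Longest linear sequence: 8 steps (steps 1, 2, 3, 4, 8, 9, 10, 11); the chain branch (steps 5, 6, 7) joins at step 8.

Steps most likely to fail, in order of risk:

Step 10. The open triketo ester may be diverted before the C2–C7 aldol: lactonisation of the C5 enol onto the allyl ester to a 4-hydroxy-2-pyranone, retro-Claisen cleavage at the doubly activated C6, or a sluggish aldol because the aryloxy group makes the C6 enolate the resting state. The fallback forms the same bond one stage earlier, with the ester still masked as the dioxinone. It sets out from 14, which would be stirred with Et3N in CH2Cl2 at rt so that the vinylogous dioxinone enolate closes onto the C7 ketone and aromatises to methyl 2-[(7-hydroxy-2,2-dimethyl-4-oxo-5-pentyl-4H-1,3-benzodioxin-6-yl)oxy]-4-methoxy-6-pentanoylbenzoate F1. Opening of this benzodioxinone with sodium allyloxide (allyl alcohol, NaH, THF, 0 °C to rt) would then give the allyl ester, and the route is rejoined at 19.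

Step 8. Carbene transfer may be lost to C–H insertion into the pentyl chain, carbene dimerisation or slow reaction of the hydrogen-bonded, hindered phenol, and prolonged heating would start to cleave the dioxinone. The fallback makes the ether by substitution. It sets out from 12, which would be chlorinated between the ketones with NCS (CH2Cl2, 0 °C, no base) to 6-(3-chloro-2,4-dioxononyl)-2,2-dimethyl-4H-1,3-dioxin-4-one F2. F2 would then be treated at 0 °C in acetone with the caesium phenoxide pre-formed from 7 and Cs2CO3, an SN2 displacement on a 2-chloro-1,3-diketone, coming back to the route at 14. Contact time and temperature must be kept low because carbonate can also trigger ring closure of the diketo-dioxinone, which is why this is not the first choice.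

Step 3. Oxidative addition or CO insertion at the doubly ortho-substituted, electron-rich bromide may stall, or the acylpalladium may be captured by the ketone enol instead of methanol. The fallback introduces the carboxyl by lithiation. It sets out from 5, which would be ketalised (ethylene glycol, TsOH, toluene, Dean–Stark) to 2-(2-bromo-3,5-dimethoxyphenyl)-2-butyl-1,3-dioxolane F3. Bromine–lithium exchange (n-BuLi, THF, −78 °C) and quenching with methyl chloroformate would give methyl 2-(2-butyl-1,3-dioxolan-2-yl)-4,6-dimethoxybenzoate F4, and aqueous HCl in THF would release the ketone, coming back to the route at 6.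

Further compounds
F1 | step 10 | methyl 2-[(7-hydroxy-2,2-dimethyl-4-oxo-5-pentyl-4H-1,3-benzodioxin-6-yl)oxy]-4-methoxy-6-pentanoylbenzoate | CCCCCc1c(Oc2cc(OC)cc(C(=O)CCCC)c2C(=O)OC)c(O)cc3OC(C)(C)OC(=O)c13
F2 | step 8 | 6-(3-chloro-2,4-dioxononyl)-2,2-dimethyl-4H-1,3-dioxin-4-one | CCCCCC(=O)C(Cl)C(=O)CC1=CC(=O)OC(C)(C)O1
F3 | step 3 | 2-(2-bromo-3,5-dimethoxyphenyl)-2-butyl-1,3-dioxolane | CCCCC1(OCCO1)c2cc(OC)cc(OC)c2Br
F4 | step 3 | methyl 2-(2-butyl-1,3-dioxolan-2-yl)-4,6-dimethoxybenzoate | CCCCC1(OCCO1)c2cc(OC)cc(OC)c2C(=O)OC
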